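Readings and results stem from a simulated flask on assumed constants; noise was put on by code.

I hold two charges against each other before anything else: this flask gets [Q] 0.50 mM and [L] 0.475 mM, so Q exceeds L, though narrowly.

common to all: L 0.475 mM

| charge | Q | E | remark | time |
|---|---|---|---|---|
| west | 0.25 mM | 5 µM | run made earlier |  |
| south | 1 mM | 5 µM | run made earlier |  |
| south-west | 0.50 mM | 10 µM | run made earlier |  |
| flask | 0.50 mM | 5.0 µM |  | 10 min |

| run | time / min | Z / % | X / % | Q / % |
|---|---|---|---|---|
| west | 0.667 | 51.0 | 32.9 | 0 |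
| west | 1.33 | 60.3 | 33.9 | 0.9 |
| west | 3.00 | 60.5 | 35.4 | 0 |
| west | 8.00 | 61.8 | 35.8 | 1.1 |
| south | 0.667 | 28.3 | 16.5 | 1.0 |
| south | 1.33 | 28.9 | 18.3 | 0 |
| south | 3.00 | 30.6 | 18.2 | 1.0 |
| south | 8.00 | 31.2 | 17.9 | 0 |
| south-west | 2.00 | 57.9 | 35.2 | 0 |
| south-west | 4.00 | 59.8 | 34.9 | 0 |
| south-west | 6.00 | 59.0 | 34.5 | 0.7 |
| south-west | 8.00 | 59.6 | 34.6 | 0 |

(standard deviation of a reading: 1 percentage point)

- ratio of Z to X at 2.0 s
- ratio of Z to X at 30 s
- ratio of Z to X at 10 min
- which of Z and X there is more of at 10 min



The south run shows what this comparison is worth. At 8.00 min Q reads 0%, yet Z and X together make 0.491 mM, close to the 0.475 mM of L charged. So I take L as the limiting reagent of the south run and, with Q above L here too, of this flask, each Z or X costing one L, and I put the Q beyond L in an unseen pool.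

I carry the unpaired share, one minus [L] charged over [Q] charged, which for this flask is 5.00%. It is a small correction that leaves 95.0% for Z plus X. South-west, with the same Q and L, reads 94.2% at 8.00 min.

South-west has twice the E and reads level, within its scatter, from 2.00 min on. If the rate goes with E, I estimate that this flask comes to the same state in about 4.00 min, less than 10 min. South-west's last reading gives a ratio of 1.72, so I expect Z near 60.1% and X near 34.9% at 10 min. I reckon nothing for the early times.

The forecast gives 1.2, 1.55 and 1.71, with Z ahead. It calls its earliest value “anywhere from strongly X-rich to the plateau ratio”.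

The flask gives 0.435, 1.64 and 1.70, with Z at 59.3% and X at 34.9%. The earliest forecast value is 2.76 times the flask's, and the other answers stand within tolerance.

    Q + E → E + G (k = 2.50 × 10⁵ L mol⁻¹ s⁻¹)
    L + E + G → E + X (k = 2.60 × 10⁷ L² mol⁻² s⁻¹)
    X + E ⇌ Z + E, rate k3*[E]*[X] forward; the back reaction follows from the equilibrium constant (K = 1.70, k = 1.20 × 10⁵ L mol⁻¹ s⁻¹)

At 10.0 min the step L + E + G → E + X has a half-life of 3.1 min for L but 23 min for G. L is down to 0.825% of its charge, while G stands at 5.78%, just above the unpaired 5.00%.

For the neighbour charged with 0.85 mM of Q, the unpaired share is 44.1%. That neighbour ends with G at 44.1%, Z at 35.2% and X at 20.7%.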